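**Plan**

- Retrosynthesis: the enol-lactone C–O bond of the (Z)-butylidene butenolide is cut first (2-en-4-ynoic acid), then the alkenyl–alkynyl bond (enol triflate + pent-1-yne), the aryl–C and O–acyl bonds at the spiro carbon (cyclobutanone + ester-bearing aryl Grignard reagent), the bond to the propyl group (aldol with propanal), and last two C–C bonds of the cyclohexene ring.
- Enabling feature: in the cyclohexene ring the butenolide β-carbon (ketone level) lies next to the carboxyl-bearing butenolide α-carbon, and that carbon is bonded to the ring-fusion carbon adjacent to the spiro carbon. With the two fusion carbons as α- and β-carbon of an enal, this is an acetoacetate joined through its central carbon and its methyl group to a cyclobutene carbaldehyde.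
- Forward order: purchased cyclobutane → cyclobutene enal → six-membered ring by amine-catalysed Michael–aldol condensation → propyl group and spiro-phthalide on the cyclobutanone → enol triflate and Sonogashira coupling → butenolide ring last.
- Stereochemistry: the (S)-prolinol silyl ether sets the fusion carbon next to the ketal, and the second fusion carbon follows because only the cis arrangement can close. Exo-face hydrogenation of a propylidene group puts the propyl group endo, exo-face aryl addition sets the spiro carbon, and anti oxy-metalation gives the Z alkene.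

Key step: step 5

Remarks
- Numbering: bicyclo[4.2.0]octane locants are kept for every intermediate (C1 and C6 ring fusion, C2 carboxyl-bearing, C3 ketone/enol, C7 cyclobutane CH2 and later propyl-bearing, C8 ketal/ketone/spiro carbon). "Exo" is the face of the two fusion hydrogens. The C6 descriptor alternates between R and S only through CIP priorities; the geometry at C1 and C6 never changes.
- The β-keto esters are drawn and named as their enols; each equilibrates with its keto form.
- Assumption: the allylic-ketal cyclobutenes 4–6 are stable below room temperature for the time needed; 6 is kept cold and in solution because a conrotatory ring opening to a dienal is conceivable.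

**Route**

Step 1
Reactants: 1 methyl 3,3-dimethoxycyclobutane-1-carboxylate
Product: 2 methyl 3,3-dimethoxy-1-(phenylselanyl)cyclobutane-1-carboxylate
Conditions: LiN(iPr)2, THF, −78 °C; PhSeBr, −78 → 0 °C
Reagents that add atoms: phenylselanyl bromide, Br[Se]c1ccccc1
Why: Deprotonation gives the ester lithium enolate, which PhSeBr selenenylates at carbon (α-selenenylation of an ester enolate); the ketal is inert to the base.

Step 2
Reactants: 2 methyl 3,3-dimethoxy-1-(phenylselanyl)cyclobutane-1-carboxylate
Product: 4 methyl 3,3-dimethoxycyclobut-1-ene-1-carboxylate, via selenoxide 3 (not isolated)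
Conditions: 30% H2O2, pyridine, CH2Cl2, 0 °C → rt
Reagents that add atoms: none
Why: Oxidation at selenium and syn-elimination of the selenoxide (selenoxide elimination) should proceed below room temperature, the cis β-hydrogens of the four-membered ring are well aligned, and since both β-methylene groups are equivalent only one conjugated cyclobutene ester can form.

Step 3
Reactants: 4 methyl 3,3-dimethoxycyclobut-1-ene-1-carboxylate
Product: 5 (3,3-dimethoxycyclobut-1-en-1-yl)methanol
Conditions: iBu2AlH (2.2 equiv), CH2Cl2, −78 °C; aq. potassium sodium tartrate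
Reagents that add atoms: none
Why: iBu2AlH reduces the conjugated ester in 1,2-fashion to the allylic alcohol (hydride reduction) without touching the alkene or, at −78 °C, the ketal.

Step 4
Reactants: 5 (3,3-dimethoxycyclobut-1-en-1-yl)methanol
Product: 6 3,3-dimethoxycyclobut-1-ene-1-carbaldehyde
Conditions: activated MnO2 (excess), CH2Cl2, 0 °C → rt; filter, use the cold solution directly
Reagents that add atoms: none
Why: Activated MnO2 oxidises the allylic alcohol to the enal under neutral, heterogeneous conditions (allylic oxidation), so the strained, acid-sensitive aldehyde is obtained by filtration alone.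

Step 5
Reactants: 6 3,3-dimethoxycyclobut-1-ene-1-carbaldehyde; 7 tert-butyl 3-oxobutanoate
Product: 10 tert-butyl (1R,6R)-3-hydroxy-8,8-dimethoxybicyclo[4.2.0]octa-2,4-diene-2-carboxylate, via keto aldehyde 8 (not isolated), via aldol 9 (not isolated)
Conditions: (S)-2-[diphenyl(trimethylsilyloxy)methyl]pyrrolidine (20 mol%), PhCO2H (20 mol%), CH2Cl2/toluene, 0 °C → rt; then p-TsOH·H2O (10 mol%), 4 Å MS, rt
Reagents that add atoms: tert-butyl 3-oxobutanoate (7), CC(=O)CC(=O)OC(C)(C)C
Why: Proposed new method: the closest known reaction is the prolinol-silyl-ether-catalysed Michael–aldol condensation of acetoacetates with β-monosubstituted acyclic enals to cyclohexenone esters, and what is new is an α,β-disubstituted cyclobutene carbaldehyde as acceptor, which is reasoned to work because the α-substituent is tied back in the four-membered ring (little allylic strain in the iminium ion) and because attack at the ring β-carbon releases cyclobutene strain. Mechanistically 6 condenses with the amine to the E,s-trans iminium ion, the central carbon of 7 adds to the ring carbon next to the ketal, the enamine is protonated to keto aldehyde 8, the methyl ketone enol attacks the formyl carbon to give aldol 9, and acid removes water to give the enone, drawn as its dienol 10. The one ring formed, the six-membered carbocycle, closes in a 6-(enolendo)-exo-trig aldol addition. C1 is set by the catalyst, whose CPh2(OSiMe3) group blocks one face of the iminium ion so that the nucleophile enters from the other and gives the 1R configuration. C6 is set by the substrate, since only a cis-1,2-disubstituted cyclobutane can bridge to the six-membered ring, the formyl-bearing carbon epimerises through the enamine before closure and stays epimerisable afterwards as the γ-carbon of the enone. The step needs conjugate rather than carbonyl (Knoevenagel) addition, which strain release on β-attack and the shielded iminium carbon should secure, and it needs the ketal to survive, which the buffered, water-scavenged medium should secure.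

Step 6
Reactants: 10 tert-butyl (1R,6R)-3-hydroxy-8,8-dimethoxybicyclo[4.2.0]octa-2,4-diene-2-carboxylate
Product: 11 tert-butyl (1R,6S)-3-hydroxy-8,8-dimethoxybicyclo[4.2.0]oct-2-ene-2-carboxylate
Conditions: H2 (1 atm), Pd/C, EtOAc, rt
Reagents that add atoms: none
Why: Heterogeneous hydrogenation saturates the disubstituted C4=C5 alkene, while the tetrasubstituted, hydrogen-bonded enol double bond of the β-keto ester, the ketal and the tert-butyl ester are not reduced and no stereocentre is touched.

Step 7
Reactants: 11 tert-butyl (1R,6S)-3-hydroxy-8,8-dimethoxybicyclo[4.2.0]oct-2-ene-2-carboxylate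
Product: 12 tert-butyl (1R,6S)-3-hydroxy-8-oxobicyclo[4.2.0]oct-2-ene-2-carboxylate
Conditions: p-TsOH·H2O (10 mol%), acetone/H2O (10:1), rt
Reagents that add atoms: water, O
Why: Acid-catalysed ketal hydrolysis driven by excess water and acetone frees the cyclobutanone under conditions too mild to cleave the tert-butyl ester or decarboxylate the β-keto ester.

Step 8
Reactants: 12 tert-butyl (1R,6S)-3-hydroxy-8-oxobicyclo[4.2.0]oct-2-ene-2-carboxylate; 13 propanal
Product: 14 tert-butyl (1R,6R)-3-hydroxy-7-(1-hydroxypropyl)-8-oxobicyclo[4.2.0]oct-2-ene-2-carboxylate (mixture at C7 and at the carbinol carbon)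
Conditions: LiN(iPr)2 (2.2 equiv), THF, −78 °C (ketone added to base); EtCHO; AcOH, −78 °C
Reagents that add atoms: propanal (13), CCC=O
Why: The first equivalent of base turns the β-keto ester into its enolate, which guards C1, C2 and C4 against deprotonation, the second removes a C7 proton of the cyclobutanone, and only this more basic enolate adds to propanal (directed aldol addition of a dianion); the two new stereocentres are removed in the next step.

Step 9
Reactants: 14 tert-butyl (1R,6R)-3-hydroxy-7-(1-hydroxypropyl)-8-oxobicyclo[4.2.0]oct-2-ene-2-carboxylate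
Product: 16 tert-butyl (1R,6R,7E)-3-hydroxy-8-oxo-7-propylidenebicyclo[4.2.0]oct-2-ene-2-carboxylate, via mesylate 15 (not isolated)
Conditions: MsCl, Et3N, CH2Cl2, −20 °C → rt
Reagents that add atoms: none
Why: Mesylation of the secondary alcohol and base-induced E1cB elimination of the β-mesyloxy ketone give the conjugated exocyclic enone (aldol dehydration); the alkene geometry is of no consequence for the next step.

Step 10
Reactants: 16 tert-butyl (1R,6R,7E)-3-hydroxy-8-oxo-7-propylidenebicyclo[4.2.0]oct-2-ene-2-carboxylate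
Product: 17 tert-butyl (1R,6S,7R)-3-hydroxy-8-oxo-7-propylbicyclo[4.2.0]oct-2-ene-2-carboxylate
Conditions: H2 (1 atm), Pd/C, EtOAc, rt
Reagents that add atoms: none
Why: Hydrogen should be delivered to the exocyclic alkene from the convex exo face of the cis-fused bicycle, opposite the six-membered ring, so C7 receives its hydrogen exo and the propyl group ends up endo (7R), the less stable epimer that equilibration could not supply (catalytic hydrogenation under substrate control).

Step 11
Reactants: 17 tert-butyl (1R,6S,7R)-3-hydroxy-8-oxo-7-propylbicyclo[4.2.0]oct-2-ene-2-carboxylate; 18 methyl 2-iodobenzoate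
Product: 20 tert-butyl (1R,6S,7R,8R)-3-hydroxy-3'-oxo-7-propyl-3'H-spiro[bicyclo[4.2.0]oct-2-ene-8,1'-[2]benzofuran]-2-carboxylate, via hydroxy ester 19 (not isolated)
Conditions: 18, iPrMgCl·LiCl, THF, −40 °C; then added to 17 pre-treated with LiN(SiMe3)2 (1.0 equiv, THF, −78 °C), LaCl3·2LiCl, −40 → 0 °C → rt
Reagents that add atoms: methyl 2-iodobenzoate (18), COC(=O)c1ccccc1I
Why: Iodine–magnesium exchange gives the ester-bearing aryl Grignard reagent, which, with LaCl3·2LiCl to suppress enolisation, should add to the strained ketone from the exo face away from both the endo propyl group and the six-membered ring, and the endo alkoxide then displaces methoxide from the neighbouring ester to close the phthalide (Grignard addition–lactonisation), fixing the spiro centre as 8R.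

Step 12
Reactants: 20 tert-butyl (1R,6S,7R,8R)-3-hydroxy-3'-oxo-7-propyl-3'H-spiro[bicyclo[4.2.0]oct-2-ene-8,1'-[2]benzofuran]-2-carboxylate
Product: 21 tert-butyl (1R,6S,7R,8R)-3'-oxo-7-propyl-3-(trifluoromethanesulfonyloxy)-3'H-spiro[bicyclo[4.2.0]oct-2-ene-8,1'-[2]benzofuran]-2-carboxylate
Conditions: Tf2O, iPr2NEt, CH2Cl2, −78 °C
Reagents that add atoms: trifluoromethanesulfonic anhydride, O=S(=O)(OS(=O)(=O)C(F)(F)F)C(F)(F)F
Why: The amine base and Tf2O sulfonylate the β-keto ester on its enol oxygen (enol triflate formation), this being the only enolisable 1,3-dicarbonyl unit, while the lactone and the tert-butyl ester are inert at −78 °C.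

Step 13
Reactants: 21 tert-butyl (1R,6S,7R,8R)-3'-oxo-7-propyl-3-(trifluoromethanesulfonyloxy)-3'H-spiro[bicyclo[4.2.0]oct-2-ene-8,1'-[2]benzofuran]-2-carboxylate; 22 pent-1-yne
Product: 23 tert-butyl (1R,6S,7R,8R)-3'-oxo-3-(pent-1-yn-1-yl)-7-propyl-3'H-spiro[bicyclo[4.2.0]oct-2-ene-8,1'-[2]benzofuran]-2-carboxylate
Conditions: PdCl2(PPh3)2 (5 mol%), CuI (10 mol%), Et3N, DMF, rt
Reagents that add atoms: pent-1-yne (22), CCCC#C
Why: Sonogashira coupling of the electron-poor alkenyl triflate with the terminal alkyne gives the 2-en-4-ynoate, in which the ring holds ester and alkyne cis as the lactonisation requires.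

Step 14
Reactants: 23 tert-butyl (1R,6S,7R,8R)-3'-oxo-3-(pent-1-yn-1-yl)-7-propyl-3'H-spiro[bicyclo[4.2.0]oct-2-ene-8,1'-[2]benzofuran]-2-carboxylate
Product: 24 (1R,6S,7R,8R)-3'-oxo-3-(pent-1-yn-1-yl)-7-propyl-3'H-spiro[bicyclo[4.2.0]oct-2-ene-8,1'-[2]benzofuran]-2-carboxylic acid
Conditions: CF3CO2H/CH2Cl2 (1:4), 0 °C → rt
Reagents that add atoms: none
Why: Acidolysis of the tert-butyl ester (loss of isobutene) frees the carboxylic acid without base, so the phthalide is not opened and no stereocentre meets epimerising conditions.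

Step 15
Reactants: 24 (1R,6S,7R,8R)-3'-oxo-3-(pent-1-yn-1-yl)-7-propyl-3'H-spiro[bicyclo[4.2.0]oct-2-ene-8,1'-[2]benzofuran]-2-carboxylic acid
Product: 25 CNP0248594.2, the (Z)-butylidene butenolide closed between the C2 carboxyl group and the alkyne carbon on C3 of 24, with the (1R,6S,7R,8R) core unchanged
Conditions: AgNO3 (10 mol%), acetone, rt, dark
Reagents that add atoms: none
Why: AgNO3 activates the alkyne for 5-exo-dig attack of the carboxylic acid oxygen, and anti addition followed by protodemetalation gives the (Z)-alkylidene butenolide (silver-catalysed cycloisomerisation of a 2-en-4-ynoic acid).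

**Compound list**

1 | methyl 3,3-dimethoxycyclobutane-1-carboxylate (commercial; also one operation from 3-oxocyclobutane-1-carboxylic acid) | COC(=O)C1CC(OC)(OC)C1 | starting material
2 | methyl 3,3-dimethoxy-1-(phenylselanyl)cyclobutane-1-carboxylate | COC(=O)C1([Se]c2ccccc2)CC(OC)(OC)C1 | intermediate
3 | methyl 3,3-dimethoxy-1-(phenylseleninyl)cyclobutane-1-carboxylate (selenoxide) | COC(=O)C1([Se](=O)c2ccccc2)CC(OC)(OC)C1 | intermediate (not isolated)
4 | methyl 3,3-dimethoxycyclobut-1-ene-1-carboxylate | COC(=O)C1=CC(OC)(OC)C1 | intermediate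
5 | (3,3-dimethoxycyclobut-1-en-1-yl)methanol | OCC1=CC(OC)(OC)C1 | intermediate
6 | 3,3-dimethoxycyclobut-1-ene-1-carbaldehyde | O=CC1=CC(OC)(OC)C1 | intermediate
7 | tert-butyl 3-oxobutanoate (tert-butyl acetoacetate) | CC(=O)CC(=O)OC(C)(C)C | starting material
8 | tert-butyl 2-[(1R,2S)-2-formyl-4,4-dimethoxycyclobutyl]-3-oxobutanoate (cis; mixture at the acetoacetate carbon) | O=C[C@H]1CC(OC)(OC)[C@H]1C(C(C)=O)C(=O)OC(C)(C)C | intermediate (not isolated)
9 | tert-butyl (1R,6S)-5-hydroxy-8,8-dimethoxy-3-oxobicyclo[4.2.0]octane-2-carboxylate (mixture at C2 and C5) | CC(C)(C)OC(=O)C1C(=O)CC(O)[C@H]2CC(OC)(OC)[C@@H]12 | intermediate (not isolated)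
10 | tert-butyl (1R,6R)-3-hydroxy-8,8-dimethoxybicyclo[4.2.0]octa-2,4-diene-2-carboxylate (dienol form of the enone keto ester, cis-fused) | CC(C)(C)OC(=O)C1=C(O)C=C[C@H]2CC(OC)(OC)[C@@H]12 | intermediate
11 | tert-butyl (1R,6S)-3-hydroxy-8,8-dimethoxybicyclo[4.2.0]oct-2-ene-2-carboxylate | CC(C)(C)OC(=O)C1=C(O)CC[C@H]2CC(OC)(OC)[C@@H]12 | intermediate
12 | tert-butyl (1R,6S)-3-hydroxy-8-oxobicyclo[4.2.0]oct-2-ene-2-carboxylate | CC(C)(C)OC(=O)C1=C(O)CC[C@H]2CC(=O)[C@@H]12 | intermediate
13 | propanal | CCC=O | starting material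
14 | tert-butyl (1R,6R)-3-hydroxy-7-(1-hydroxypropyl)-8-oxobicyclo[4.2.0]oct-2-ene-2-carboxylate (mixture at C7 and the carbinol carbon) | CC(C)(C)OC(=O)C1=C(O)CC[C@H]2C(C(O)CC)C(=O)[C@@H]12 | intermediate
15 | tert-butyl (1R,6R)-3-hydroxy-7-[1-(methanesulfonyloxy)propyl]-8-oxobicyclo[4.2.0]oct-2-ene-2-carboxylate | CC(C)(C)OC(=O)C1=C(O)CC[C@H]2C(C(CC)OS(C)(=O)=O)C(=O)[C@@H]12 | intermediate (not isolated)
16 | tert-butyl (1R,6R,7E)-3-hydroxy-8-oxo-7-propylidenebicyclo[4.2.0]oct-2-ene-2-carboxylate | CC(C)(C)OC(=O)C1=C(O)CC[C@H]2/C(=C\CC)C(=O)[C@@H]12 | intermediate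
17 | tert-butyl (1R,6S,7R)-3-hydroxy-8-oxo-7-propylbicyclo[4.2.0]oct-2-ene-2-carboxylate (propyl endo) | CC(C)(C)OC(=O)C1=C(O)CC[C@H]2[C@@H](CCC)C(=O)[C@@H]12 | intermediate
18 | methyl 2-iodobenzoate | COC(=O)c1ccccc1I | starting material
19 | tert-butyl (1R,6S,7R,8R)-3,8-dihydroxy-8-[2-(methoxycarbonyl)phenyl]-7-propylbicyclo[4.2.0]oct-2-ene-2-carboxylate (present as its magnesium alkoxide; aryl exo, oxygen endo) | CC(C)(C)OC(=O)C1=C(O)CC[C@H]2[C@@H](CCC)[C@](O)(c3ccccc3C(=O)OC)[C@@H]12 | intermediate (not isolated)
20 | tert-butyl (1R,6S,7R,8R)-3-hydroxy-3'-oxo-7-propyl-3'H-spiro[bicyclo[4.2.0]oct-2-ene-8,1'-[2]benzofuran]-2-carboxylate | CC(C)(C)OC(=O)C1=C(O)CC[C@H]2[C@@H](CCC)[C@@]3(OC(=O)c4ccccc43)[C@@H]12 | intermediate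
21 | tert-butyl (1R,6S,7R,8R)-3'-oxo-7-propyl-3-(trifluoromethanesulfonyloxy)-3'H-spiro[bicyclo[4.2.0]oct-2-ene-8,1'-[2]benzofuran]-2-carboxylate | CC(C)(C)OC(=O)C1=C(OS(=O)(=O)C(F)(F)F)CC[C@H]2[C@@H](CCC)[C@@]3(OC(=O)c4ccccc43)[C@@H]12 | intermediate
22 | pent-1-yne | CCCC#C | starting material
23 | tert-butyl (1R,6S,7R,8R)-3'-oxo-3-(pent-1-yn-1-yl)-7-propyl-3'H-spiro[bicyclo[4.2.0]oct-2-ene-8,1'-[2]benzofuran]-2-carboxylate | CC(C)(C)OC(=O)C1=C(C#CCCC)CC[C@H]2[C@@H](CCC)[C@@]3(OC(=O)c4ccccc43)[C@@H]12 | intermediate
24 | (1R,6S,7R,8R)-3'-oxo-3-(pent-1-yn-1-yl)-7-propyl-3'H-spiro[bicyclo[4.2.0]oct-2-ene-8,1'-[2]benzofuran]-2-carboxylic acid | OC(=O)C1=C(C#CCCC)CC[C@H]2[C@@H](CCC)[C@@]3(OC(=O)c4ccccc43)[C@@H]12 | intermediate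
25 | CNP0248594.2: cis-fused cyclobutane carrying an endo propyl group and a spiro-phthalide (aryl exo, lactone oxygen endo), fused to a 4,5,6,7-tetrahydro-(Z)-3-butylidenephthalide; (1R,6S,7R,8R) in the route numbering | CCC/C=C1\OC(=O)C2=C1CC[C@H]1[C@@H](CCC)[C@@]3(OC(=O)c4ccccc43)[C@@H]21 | target

**Step count and risks**

Total step count: 15. Longest linear sequence: 15 steps (1 → 25); the aryl Grignard reagent is made within step 11.

Steps most likely to fail:

1. Step 5 (proposed new method). The bulky secondary amine may condense too slowly with the α-branched enal, the acetoacetate may add without useful facial discrimination, or carbonyl addition and thermal opening of the cyclobutene may outrun conjugate addition. The fallback uses known chemistry, sets out from 6 and 7 and returns at 11. The annulation is run as a classical base-initiated Robinson-type sequence without a chiral controller: catalytic DBU in THF at 0 °C for the Michael addition of the acetoacetate enolate, which needs no iminium ion, then pyrrolidinium acetate and p-TsOH for aldol condensation. This gives 8, 9 and 10 together with their mirror images tert-butyl 2-[(1S,2R)-2-formyl-4,4-dimethoxycyclobutyl]-3-oxobutanoate F1, tert-butyl (1S,6R)-5-hydroxy-8,8-dimethoxy-3-oxobicyclo[4.2.0]octane-2-carboxylate F2 and tert-butyl (1S,6S)-3-hydroxy-8,8-dimethoxybicyclo[4.2.0]octa-2,4-diene-2-carboxylate F3. Hydrogenation as in step 6 gives 11 with its enantiomer tert-butyl (1S,6R)-3-hydroxy-8,8-dimethoxybicyclo[4.2.0]oct-2-ene-2-carboxylate F4. Preparative chromatography on a chiral stationary phase (supercritical CO2, amylose carbamate) then separates 11, and the route continues at step 7.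

2. Step 8. Deprotonation may occur at C4 of the keto ester enolate instead of C7, the cyclobutanone enolate may condense with unreacted ketone, and in step 9 the free keto ester may add to the new enone. The fallback sets out from 12 and returns at 16. The keto ester is masked first: NaH and MOMCl in THF at 0 °C give the enol ether tert-butyl (1R,6S)-3-(methoxymethoxy)-8-oxobicyclo[4.2.0]oct-2-ene-2-carboxylate F5. With no acidic 1,3-dicarbonyl proton left, one equivalent of LiN(iPr)2 enolises only the cyclobutanone CH2, and propanal gives tert-butyl (1R,6R)-7-(1-hydroxypropyl)-3-(methoxymethoxy)-8-oxobicyclo[4.2.0]oct-2-ene-2-carboxylate F6. MsCl and Et3N convert it through the mesylate tert-butyl (1R,6R)-7-[1-(methanesulfonyloxy)propyl]-3-(methoxymethoxy)-8-oxobicyclo[4.2.0]oct-2-ene-2-carboxylate F7 into tert-butyl (1R,6R,7E)-3-(methoxymethoxy)-8-oxo-7-propylidenebicyclo[4.2.0]oct-2-ene-2-carboxylate F8. Dilute HCl in THF cleaves the MOM enol ether and returns 16.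

3. Step 11. The ester-bearing Grignard reagent may decompose or act as a base before it adds, which would enolise the ketone and erase the endo configuration at C7. The fallback sets out from 17 and returns at 20. A robust aryl nucleophile with the future lactone carbon at the aldehyde level is used: [2-(dimethoxymethyl)phenyl]lithium (from 1-bromo-2-(dimethoxymethyl)benzene and nBuLi), transmetalated with CeCl3. It adds to the lithium enolate of 17 from the exo face to give tert-butyl (1R,6S,7R,8R)-8-[2-(dimethoxymethyl)phenyl]-3,8-dihydroxy-7-propylbicyclo[4.2.0]oct-2-ene-2-carboxylate F9. Pyridinium p-toluenesulfonate in wet acetone unmasks the aldehyde, which closes to the lactol tert-butyl (1R,6S,7R,8R)-3,3'-dihydroxy-7-propyl-3'H-spiro[bicyclo[4.2.0]oct-2-ene-8,1'-[2]benzofuran]-2-carboxylate F10. Ag2CO3 on Celite in warm toluene oxidises the lactol to lactone 20.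

Further compounds
F1 | step 5 | tert-butyl 2-[(1S,2R)-2-formyl-4,4-dimethoxycyclobutyl]-3-oxobutanoate (enantiomer of 8) | O=C[C@@H]1CC(OC)(OC)[C@@H]1C(C(C)=O)C(=O)OC(C)(C)C
F2 | step 5 | tert-butyl (1S,6R)-5-hydroxy-8,8-dimethoxy-3-oxobicyclo[4.2.0]octane-2-carboxylate (enantiomer of 9) | CC(C)(C)OC(=O)C1C(=O)CC(O)[C@@H]2CC(OC)(OC)[C@H]12
F3 | step 5 | tert-butyl (1S,6S)-3-hydroxy-8,8-dimethoxybicyclo[4.2.0]octa-2,4-diene-2-carboxylate (enantiomer of 10) | CC(C)(C)OC(=O)C1=C(O)C=C[C@@H]2CC(OC)(OC)[C@H]12
F4 | step 5 | tert-butyl (1S,6R)-3-hydroxy-8,8-dimethoxybicyclo[4.2.0]oct-2-ene-2-carboxylate (enantiomer of 11) | CC(C)(C)OC(=O)C1=C(O)CC[C@@H]2CC(OC)(OC)[C@H]12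
F5 | step 8 | tert-butyl (1R,6S)-3-(methoxymethoxy)-8-oxobicyclo[4.2.0]oct-2-ene-2-carboxylate | CC(C)(C)OC(=O)C1=C(OCOC)CC[C@H]2CC(=O)[C@@H]12
F6 | step 8 | tert-butyl (1R,6R)-7-(1-hydroxypropyl)-3-(methoxymethoxy)-8-oxobicyclo[4.2.0]oct-2-ene-2-carboxylate | CC(C)(C)OC(=O)C1=C(OCOC)CC[C@H]2C(C(O)CC)C(=O)[C@@H]12
F7 | step 8 | tert-butyl (1R,6R)-7-[1-(methanesulfonyloxy)propyl]-3-(methoxymethoxy)-8-oxobicyclo[4.2.0]oct-2-ene-2-carboxylate | CC(C)(C)OC(=O)C1=C(OCOC)CC[C@H]2C(C(CC)OS(C)(=O)=O)C(=O)[C@@H]12
F8 | step 8 | tert-butyl (1R,6R,7E)-3-(methoxymethoxy)-8-oxo-7-propylidenebicyclo[4.2.0]oct-2-ene-2-carboxylate | CC(C)(C)OC(=O)C1=C(OCOC)CC[C@H]2/C(=C\CC)C(=O)[C@@H]12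
F9 | step 11 | tert-butyl (1R,6S,7R,8R)-8-[2-(dimethoxymethyl)phenyl]-3,8-dihydroxy-7-propylbicyclo[4.2.0]oct-2-ene-2-carboxylate | CC(C)(C)OC(=O)C1=C(O)CC[C@H]2[C@@H](CCC)[C@](O)(c3ccccc3C(OC)OC)[C@@H]12
F10 | step 11 | tert-butyl (1R,6S,7R,8R)-3,3'-dihydroxy-7-propyl-3'H-spiro[bicyclo[4.2.0]oct-2-ene-8,1'-[2]benzofuran]-2-carboxylate (lactol, mixture at C3') | CC(C)(C)OC(=O)C1=C(O)CC[C@H]2[C@@H](CCC)[C@@]3(OC(O)c4ccccc43)[C@@H]12
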